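The readings are simulated for an exercise.

Follow the temperature down to Wednesday's, −5 °C, and ask how much target 2.5 min can hold there.

| setting | teal | ochre | Monday's | Sunday's | Wednesday's |
|---|---|---|---|---|---|
| substrate | 5 mM | 7.5 mM | 10 mM | 10 mM | 10 mM |
| fresh partner | 15 mM | 15 mM | 15.0 mM | 15.0 mM | 15.0 mM |
| gas | 0.67 mM (held) | 0.67 mM (held) | 0.67 mM (held) | 0.67 mM (held) | 0.67 mM (held) |
| temperature | −10 °C | 25 °C | 55 °C | 25 °C | −5 °C |
| remark | run made earlier | run made earlier |  |  |  |
| time |  |  | 2.5 min | 2.5 min | 2.5 min |

| run | time / min | target / % |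
|---|---|---|
| teal | 8.00 | 99.4 |
| teal | 15.0 | 99.7 |
| teal | 25.0 | 99.5 |
| teal | 30.0 | 100.3 |
| teal | 40.0 | 99.5 |
| teal | 50.0 | 99.2 |
| ochre | 0.667 | 64.5 |
| ochre | 2.00 | 98.1 |
| ochre | 3.00 | 96.7 |
| ochre | 4.00 | 96.2 |
| ochre | 6.00 | 94.7 |
| ochre | 8.00 | 92.9 |

(readings scatter by 0.3 percentage points)

- at the start none of the gas is in solution

- the flask with the highest amount of target, in percent of the substrate charged ("all alike" if they lie within 1.5 percentage points) (Monday's / Sunday's / Wednesday's / all alike)
- final target, as a percentage of the substrate charged, in Monday's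
- final target, as a percentage of the substrate charged, in Sunday's
- final target, as a percentage of the substrate charged, in Wednesday's

Start from ochre's first reading, which gives 7.25 mM min⁻¹. This is the making rate, the mM of target formed per minute. Assume it does not depend on the charge, that is, zero order in substrate. Teal still reads 99.2% at 50.0 min, so count no loss in the cold.

Now bound Wednesday's from above. Take it that Wednesday's, colder than ochre, makes target no faster; 2.5 min at ochre's rate gives 18.1 mM, more than the 10 mM charged. The ceiling therefore stays at 100 percent.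

Then bound it from below. Teal, at −10 °C, already read 99.4% of its 5 mM at 8.00 min, so its rate was at least 0.621 mM min⁻¹. By itself that gives 15.5%.

Tighten this floor. The logarithm of an Arrhenius rate bends downward against temperature, so a straight line in ln(rate) from teal's floor to ochre's rate runs under the curve. At −5 °C the line reads 0.883 mM min⁻¹, which makes the floor 22.1%. My hand stops at this bracket, from 22.1% to 100 percent.

The forecast names Sunday's as richest, with 62% for Monday's, 97.8% for Sunday's and 45% for Wednesday's: "so Wednesday's is incomplete at 2.5 min, about 45%". Its Wednesday figure stands inside the bracket, above the floor.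

Wednesday's ends at 75.7%, above the floor and 31 percentage points above the forecast; Monday's ends at 63.2%, while Sunday's holds the most, 97.6%.

Here is the scheme that ran:

    substrate + coupling partner → open intermediate (k = 231 L mol⁻¹ s⁻¹, Ea = 44.0 kJ mol⁻¹)
    coupling partner + fresh partner → second intermediate (k = 1020 L mol⁻¹ s⁻¹, Ea = 42.0 kJ mol⁻¹)
    open intermediate + second intermediate → target (k = 18.5 L mol⁻¹ s⁻¹, Ea = 42.0 kJ mol⁻¹)
    2 open intermediate → homo product (k = 0.481 L mol⁻¹ s⁻¹, Ea = 54.0 kJ mol⁻¹)
    gas ⇌ coupling partner, rate k5*(csat - [coupling partner]) (kL = 1.06 s⁻¹)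
    target → over-reaction product (k = 1.55 × 10⁻⁴ s⁻¹, Ea = 86.0 kJ mol⁻¹)
    (constants at 25 °C)

At 2.50 min Wednesday's still holds 15.2% as open intermediate and 8.67% as substrate. Wednesday's mean making rate over 2.5 min is 3.03 mM min⁻¹, faster than the floor rate and slower than ochre's. Carry ochre's rate to Sunday's: at 1.25 min it gives 90.6% target, and Sunday's holds 96.2%.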